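All constants are those of an exercise; what happens was integrated by code.

Q, the product, can leave the solution as crystals G, and the dispute over this flask is whether it does.

X 20 mM (fed, over 1.2 s); E 0.400 mM; time 6.0 min; the fed solution adds 0.50 times the starting volume

    X ⇌ Z (K1 = 2.1, k1 = 0.070 s⁻¹)
    Z ⇌ Q (K2 = 8.7, k2 = 0.14 s⁻¹)
    G ⇌ Q, rate k3*(cs3 - [Q]) while solid is left; crystals form when [Q] > cs3 (cs3 = 11 mM, k3 = 3.1 s⁻¹)
    Z + E → Z.E (k4 = 1.4 M⁻¹ s⁻¹)

- for Q the G are counted in
- charges are per starting volume, the dose included; the dosed solution carries all of it
- as a solid, counted per litre of solution: G
- the reaction counts as stopped when no species that holds the X changes by six tenths of a point or more over the second half of the time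
- run time (flask): 6.0 min

1. at 6.0 min, what has stopped the reaction, if anything has (it is still moving / all of X has reacted / forward and back rates have come level)
2. the Q standing at 6.0 min, as a percentage of the X charged
3. the Z standing at 6.0 min, as a percentage of the X charged

Two chemists dispute this flask, and they start from common ground: the dose is in after 1.2 s and the volume has grown, so the charge stands at 13.3 mM. The first two steps, each taken alone and both ways together, relax with half-lives of 0.112 min and 0.0740 min, short against 6.0 min, while Z, by the step to Z.E alone with E as charged, has a half-life of 21 min, long against it, so both reckon X, Z and Q as a pre-equilibrium with a slow leak.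

The first chemist holds the share view: the two constants divide the charge among the three species, whatever its size, so Z takes 9.83% of it, and c(Q) comes to 11.4 mM, which is above the solubility by 0.400 mM, a margin this chemist sets aside as too thin to matter.

The second chemist holds the ceiling view: that excess crystallises, c(Q) stays at 11 mM while G is there, and the ceiling of c(Z) is 1.26 mM, the solubility of Q divided by K2, a concentration that, while G is there and step 2 stands balanced, does not grow with the charge of X, so that under those conditions Z's percentage falls as that charge rises.

I side with the ceiling, and by hand it gives Z as 9.48% of the X charged and Q, crystals counted in, as 86.0%, with nothing yet taken off for Z.E.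

The forecast is the second chemist's number: “crystals form and pin dissolved Q”, with Z at 9.47%, Q at 85%, lower than my figure, and as the state at the end: forward and back rates have come level.

The flask gives Z at 9.47% and Q at 85.0%, its state at the end being: forward and back rates have come level, and G stands at 2.50% of the X charged at 6.00 min, so crystals are present and the ceiling view stands. The share view keeps the region where c(Q) stays under 11 mM, and, with E and the time held, Z's percentage holds within 5 points of itself down to at least 2.5 mM of X. In the neighbour flask with 80 mM of X the charge stands at 53.3 mM, the ceiling makes Z 2.36% of it, and that flask stands at 2.37%.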